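**Strategy**

The route rests on disconnecting ring C of the flavonol at C4–C4a and O1–C2. Ring A carries oxygen on every carbon except C4a, the only free position ortho to O1, so a propargyl group on O1 can migrate to one place only. Heating the aryl 1-arylpropargyl ether triggers Claisen rearrangement, hydrogen shift and oxa-6π ring closure, which forge C4–C4a, re-form O1–C2 and close ring C as a 2-aryl-2H-chromene in one operation. The precursor is the Mitsunobu ether of 2,3,4,5-tetramethoxyphenol and racemic 1-[2,5-bis(benzyloxy)phenyl]prop-2-yn-1-ol. Dihydroxylation of C3=C4, oxidation to the flavonol and BCl3 deprotection finish the synthesis.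

Key step: step 6

Remark: flavone numbering is used (O1, C2, C3, C4, C4a, C5–C8, C8a; ring A is the benzo ring, ring C the pyran ring, ring B the 2-aryl group). The target has no stereocentre, so every stereocentre of an intermediate is racemic and is erased by step 8.

**Route**

Step 1
Reactants: 1 1,2,3,4-tetramethoxybenzene
Product: 3 2,3,4,5-tetramethoxybenzaldehyde, via iminium chloride 2 (not isolated)
Conditions: POCl3, DMF, 0 → 80 °C; then H2O, rt
Reagents that add atoms: N,N-dimethylformamide, CN(C)C=O (formyl carbon); water, O (carbonyl oxygen)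
Why: Vilsmeier–Haack formylation should occur at either of the two equivalent free ring carbons of 1, each ortho and para to a methoxy group, and hydrolysis of iminium salt 2 releases the aldehyde.

Step 2
Reactants: 3 2,3,4,5-tetramethoxybenzaldehyde
Product: 5 2,3,4,5-tetramethoxyphenol, via aryl formate 4 (not isolated)
Conditions: mCPBA, CH2Cl2, 0 °C → rt; then K2CO3 (cat.), MeOH, rt
Reagents that add atoms: mCPBA, O=C(OO)c1cccc(Cl)c1
Why: Baeyer–Villiger (Dakin-type) oxidation should proceed with migration of the electron-rich aryl group, which has ortho and para methoxy donors, to give formate 4, and base-catalysed methanolysis then frees the phenol.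

Step 3
Reactants: 6 2,5-dihydroxybenzaldehyde
Product: 7 2,5-bis(benzyloxy)benzaldehyde
Conditions: BnBr, K2CO3, DMF, 60 °C
Reagents that add atoms: benzyl bromide, BrCc1ccccc1
Why: Double Williamson etherification of the two phenols with a reactive benzylic halide under carbonate conditions is standard, and the aldehyde has no enolisable position.

Step 4
Reactants: 7 2,5-bis(benzyloxy)benzaldehyde; 8 ethynylmagnesium bromide
Product: 10 rac-1-[2,5-bis(benzyloxy)phenyl]prop-2-yn-1-ol, via magnesium alkoxide 9 (not isolated)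
Conditions: THF, 0 °C; then sat. aq. NH4Cl
Reagents that add atoms: ethynylmagnesium bromide (8), C#C[Mg]Br
Why: Grignard 1,2-addition of the acetylide to the non-enolisable aldehyde should give the propargylic alcohol, whose new stereocentre forms without control (racemic) and is destroyed in step 6.

Step 5
Reactants: 5 2,3,4,5-tetramethoxyphenol; 10 rac-1-[2,5-bis(benzyloxy)phenyl]prop-2-yn-1-ol
Product: 11 rac-1-({1-[2,5-bis(benzyloxy)phenyl]prop-2-yn-1-yl}oxy)-2,3,4,5-tetramethoxybenzene
Conditions: PPh3, DIAD, THF, 0 °C → rt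
Reagents that add atoms: none
Why: Mitsunobu etherification, in which the phenol (pKa about 10) is acidic enough to protonate the betaine and its phenoxide displaces the oxyphosphonium group at the activated propargylic carbon; the configuration of this centre is immaterial.

Step 6
Reactants: 11 rac-1-({1-[2,5-bis(benzyloxy)phenyl]prop-2-yn-1-yl}oxy)-2,3,4,5-tetramethoxybenzene
Product: 15 rac-2-[2,5-bis(benzyloxy)phenyl]-5,6,7,8-tetramethoxy-2H-chromene, via allenyl dienone 12 (not isolated), via ortho-allenylphenol 13 (not isolated), via ortho-quinone methide 14 (not isolated)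
Conditions: 1,2-dichlorobenzene (degassed), BHT (cat.), 170 °C, Ar
Reagents that add atoms: none
Why: On heating, an aromatic Claisen ([3,3]-sigmatropic) rearrangement bonds the alkyne terminus to C4a and gives allenyl dienone 12, which enolises to ortho-allenylphenol 13; a [1,5]-hydrogen shift from the phenolic oxygen to the central allene carbon then produces ortho-quinone methide 14, whose oxa-6π electrocyclisation joins O1 to C2. The closest known reaction type is the thermal rearrangement of aryl propargyl ethers to 2H-chromenes. Ring C closes as a six-membered pyran by a thermal, disrotatory 6π electrocyclisation of the O=C8a–C4a=C4–C3=C2 oxatriene, not by nucleophilic attack of oxygen on the allene. The only new stereocentre, C2, comes from achiral 14 with no controlling element and is racemic, which is harmless because C2 becomes sp2 in step 8. The step needs regioselective migration to C4a and chromene rather than benzofuran formation: C4a is the one ortho carbon of ring A that bears hydrogen (migration to methoxy-bearing C8 can only revert, since that dienone cannot enolise), and neutral, base-free heating keeps the allenylphenol from cyclising through its phenoxide to a benzofuran.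

Step 7
Reactants: 15 rac-2-[2,5-bis(benzyloxy)phenyl]-5,6,7,8-tetramethoxy-2H-chromene
Product: 16 rac-(2R,3S,4S)-2-[2,5-bis(benzyloxy)phenyl]-5,6,7,8-tetramethoxy-3,4-dihydro-2H-chromene-3,4-diol (2,3-trans-3,4-cis)
Conditions: OsO4 (cat.), NMO, acetone/H2O, rt
Reagents that add atoms: osmium tetroxide, O=[Os](=O)(=O)=O (catalytic carrier of both oxygens); N-methylmorpholine N-oxide, C[N+]1([O-])CCOCC1 (stoichiometric oxygen source); water, O (hydrolysis of the osmate ester)
Why: Upjohn dihydroxylation adds both oxygens syn to the only alkene, from the face opposite the C2 aryl group, which sets the 2,3-trans-3,4-cis relative configuration by substrate control (racemic; all three centres are removed in step 8).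

Step 8
Reactants: 16 rac-(2R,3S,4S)-2-[2,5-bis(benzyloxy)phenyl]-5,6,7,8-tetramethoxy-3,4-dihydro-2H-chromene-3,4-diol
Product: 19 2-[2,5-bis(benzyloxy)phenyl]-3-hydroxy-5,6,7,8-tetramethoxy-4H-chromen-4-one, via hydroxy ketone 17 (not isolated), via 3,4-dione 18 (not isolated)
Conditions: 2-iodoxybenzoic acid (IBX), DMSO, rt → 50 °C
Reagents that add atoms: none
Why: 2-Iodoxybenzoic acid oxidises vicinal diols to 1,2-diones without C–C cleavage, the benzylic C4 carbinol going first to hydroxy ketone 17 and then to dione 18, whose doubly activated C2–H tautomerises spontaneously to the conjugated 3-hydroxychromone.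

Step 9
Reactants: 19 2-[2,5-bis(benzyloxy)phenyl]-3-hydroxy-5,6,7,8-tetramethoxy-4H-chromen-4-one
Product: 20 2-(2,5-dihydroxyphenyl)-3,5-dihydroxy-6,7,8-trimethoxy-4H-chromen-4-one (target)
Conditions: BCl3, C6HMe5, CH2Cl2, −78 → 0 °C, Ar; then H2O
Reagents that add atoms: none
Why: Lewis-acid ether cleavage, in which BCl3 with pentamethylbenzene as benzyl-cation trap removes the aryl benzyl ethers at low temperature and boron chelated between the C4 carbonyl and the peri C5 oxygen cleaves that methyl ether selectively, the C6, C7 and C8 methoxy groups lacking such activation.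

**Compound list**

1 | 1,2,3,4-tetramethoxybenzene | COc1ccc(OC)c(OC)c1OC | starting material
2 | N,N-dimethyl-1-(2,3,4,5-tetramethoxyphenyl)methaniminium chloride | C[N+](C)=Cc1cc(OC)c(OC)c(OC)c1OC.[Cl-] | intermediate
3 | 2,3,4,5-tetramethoxybenzaldehyde | O=Cc1cc(OC)c(OC)c(OC)c1OC | intermediate
4 | 2,3,4,5-tetramethoxyphenyl formate | O=COc1cc(OC)c(OC)c(OC)c1OC | intermediate
5 | 2,3,4,5-tetramethoxyphenol | Oc1cc(OC)c(OC)c(OC)c1OC | intermediate
6 | 2,5-dihydroxybenzaldehyde | O=Cc1cc(O)ccc1O | starting material
7 | 2,5-bis(benzyloxy)benzaldehyde | O=Cc1cc(OCc2ccccc2)ccc1OCc1ccccc1 | intermediate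
8 | ethynylmagnesium bromide | C#C[Mg]Br | starting material
9 | bromomagnesium 1-[2,5-bis(benzyloxy)phenyl]prop-2-yn-1-olate (racemic) | C#CC(O[Mg]Br)c1cc(OCc2ccccc2)ccc1OCc1ccccc1 | intermediate
10 | rac-1-[2,5-bis(benzyloxy)phenyl]prop-2-yn-1-ol | C#CC(O)c1cc(OCc2ccccc2)ccc1OCc1ccccc1 | intermediate
11 | rac-1-({1-[2,5-bis(benzyloxy)phenyl]prop-2-yn-1-yl}oxy)-2,3,4,5-tetramethoxybenzene | C#CC(Oc1cc(OC)c(OC)c(OC)c1OC)c1cc(OCc2ccccc2)ccc1OCc1ccccc1 | intermediate
12 | 6-{3-[2,5-bis(benzyloxy)phenyl]propa-1,2-dien-1-yl}-2,3,4,5-tetramethoxycyclohexa-2,4-dien-1-one (mixture of stereoisomers) | O=C1C(OC)=C(OC)C(OC)=C(OC)C1C=C=Cc1cc(OCc2ccccc2)ccc1OCc1ccccc1 | intermediate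
13 | 2-{3-[2,5-bis(benzyloxy)phenyl]propa-1,2-dien-1-yl}-3,4,5,6-tetramethoxyphenol (racemic allene) | Oc1c(OC)c(OC)c(OC)c(OC)c1C=C=Cc1cc(OCc2ccccc2)ccc1OCc1ccccc1 | intermediate
14 | (6Z)-6-{(2E)-3-[2,5-bis(benzyloxy)phenyl]prop-2-en-1-ylidene}-2,3,4,5-tetramethoxycyclohexa-2,4-dien-1-one (styryl geometry drawn E; either geometry closes) | O=C1C(OC)=C(OC)C(OC)=C(OC)/C1=C/C=C/c1cc(OCc2ccccc2)ccc1OCc1ccccc1 | intermediate
15 | rac-2-[2,5-bis(benzyloxy)phenyl]-5,6,7,8-tetramethoxy-2H-chromene | COc1c(OC)c(OC)c2C=CC(c3cc(OCc4ccccc4)ccc3OCc3ccccc3)Oc2c1OC | intermediate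
16 | rac-(2R,3S,4S)-2-[2,5-bis(benzyloxy)phenyl]-5,6,7,8-tetramethoxy-3,4-dihydro-2H-chromene-3,4-diol (one enantiomer drawn) | O[C@@H]1[C@H](O)[C@@H](c2cc(OCc3ccccc3)ccc2OCc2ccccc2)Oc2c(OC)c(OC)c(OC)c(OC)c12 | intermediate
17 | rac-(2R,3R)-2-[2,5-bis(benzyloxy)phenyl]-3-hydroxy-5,6,7,8-tetramethoxy-2,3-dihydro-4H-chromen-4-one (trans; one enantiomer drawn) | O=C1[C@H](O)[C@@H](c2cc(OCc3ccccc3)ccc2OCc2ccccc2)Oc2c(OC)c(OC)c(OC)c(OC)c12 | intermediate
18 | rac-2-[2,5-bis(benzyloxy)phenyl]-5,6,7,8-tetramethoxy-2H-chromene-3,4-dione | O=C1C(=O)C(c2cc(OCc3ccccc3)ccc2OCc2ccccc2)Oc2c(OC)c(OC)c(OC)c(OC)c12 | intermediate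
19 | 2-[2,5-bis(benzyloxy)phenyl]-3-hydroxy-5,6,7,8-tetramethoxy-4H-chromen-4-one | COc1c(OC)c(OC)c2c(=O)c(O)c(-c3cc(OCc4ccccc4)ccc3OCc3ccccc3)oc2c1OC | intermediate
20 | 2-(2,5-dihydroxyphenyl)-3,5-dihydroxy-6,7,8-trimethoxy-4H-chromen-4-one | COc1c(OC)c(O)c2c(=O)c(O)c(-c3cc(O)ccc3O)oc2c1OC | target

**Step count and risks**

Total step count: 9. Longest linear sequence: 7 steps (steps 1, 2, 5, 6, 7, 8, 9; the branch through steps 3, 4, 5–9 is equally long).

Steps most likely to fail:

1. Step 6. The propargylic C–O bond is activated by both the alkyne and the alkoxy-substituted aryl group, so at 170 °C it may ionise instead of rearranging; the terminal alkyne may also oligomerise, or the allenylphenol may divert to a benzofuran. The fallback sets out from 5 and 7 and builds ring C from a chalcone. Phenol 5 would be C-acetylated at its only free ring carbon (AcOH, BF3·OEt2, 90 °C) to give 1-(2-hydroxy-3,4,5,6-tetramethoxyphenyl)ethan-1-one F1. Claisen–Schmidt condensation of this ketone with aldehyde 7 (KOH, EtOH, rt) would give (2E)-3-[2,5-bis(benzyloxy)phenyl]-1-(2-hydroxy-3,4,5,6-tetramethoxyphenyl)prop-2-en-1-one F2. Luche 1,2-reduction (NaBH4, CeCl3·7H2O, MeOH/THF, 0 °C) would give rac-2-{(2E)-3-[2,5-bis(benzyloxy)phenyl]-1-hydroxyprop-2-en-1-yl}-3,4,5,6-tetramethoxyphenol F3. Mild acid (AcOH, 40 °C) should dehydrate this ortho-hydroxybenzylic alcohol to ortho-quinone methide 14, which closes as before, so the fallback rejoins the route at 15.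

2. Step 8. The double oxidation may stall at the hydroxy ketone, cleave the C3–C4 glycol bond or over-oxidise the product enol. The fallback sets out from 16 and separates the two oxidations. DDQ (1,4-dioxane, rt) should dehydrogenate only the electron-rich benzylic C4 carbinol and give hydroxy ketone 17, now isolated. Iodine with KOAc in AcOH at 90 °C would then oxidise its enediol tautomer, the standard dihydroflavonol-to-flavonol conversion, and rejoin the route at 19. No compound outside the list is made.

3. Step 9. Excess BCl3 may remove a second methyl group (at C6), benzyl cations may alkylate the hydroquinone ring, or cleavage may stop short; the free hydroquinone may also oxidise in air during work-up. The fallback sets out from 19 and splits the deprotection by mechanism. Hydrogenolysis (H2, Pd/C, EtOAc/MeOH, rt) would remove both benzyl groups and give 2-(2,5-dihydroxyphenyl)-3-hydroxy-5,6,7,8-tetramethoxy-4H-chromen-4-one F4. AlCl3 in MeCN (rt → 50 °C, then dilute aq. HCl, under Ar) would then cleave only the peri-chelated C5 methyl ether and reach 20.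

**Further compounds**

F1 | step 6 | 1-(2-hydroxy-3,4,5,6-tetramethoxyphenyl)ethan-1-one | CC(=O)c1c(O)c(OC)c(OC)c(OC)c1OC
F2 | step 6 | (2E)-3-[2,5-bis(benzyloxy)phenyl]-1-(2-hydroxy-3,4,5,6-tetramethoxyphenyl)prop-2-en-1-one | O=C(/C=C/c1cc(OCc2ccccc2)ccc1OCc1ccccc1)c1c(O)c(OC)c(OC)c(OC)c1OC
F3 | step 6 | rac-2-{(2E)-3-[2,5-bis(benzyloxy)phenyl]-1-hydroxyprop-2-en-1-yl}-3,4,5,6-tetramethoxyphenol | OC(/C=C/c1cc(OCc2ccccc2)ccc1OCc1ccccc1)c1c(O)c(OC)c(OC)c(OC)c1OC
F0 | step 8 | none | none
F4 | step 9 | 2-(2,5-dihydroxyphenyl)-3-hydroxy-5,6,7,8-tetramethoxy-4H-chromen-4-one | COc1c(OC)c(OC)c2c(=O)c(O)c(-c3cc(O)ccc3O)oc2c1OC
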